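**Plan**

- Feature: in the oxolane ring (O1, C2–C5) the chain C2–C3–C4–C5 carries aryl, CH2OH, CH2OH and aryl all on one face (meso, all-cis). This is the substitution pattern of the endo adduct of an (E,E)-1,4-diarylbutadiene with maleic anhydride, a cyclohexene whose CH=CH unit spans C2 and C5 where O1 has to stand.
- Cuts: first O1–C5 (ether closure). Then C2–O and C5–O go back to C2–CHO and C5–CHO (Baeyer–Villiger), the two CHO groups go back to the ring alkene (ozonolysis), and C2–C3 and C4–C5 are cut last (retro-Diels–Alder). The diene is cut at one double bond (Horner–Wadsworth–Emmons) into two syringaldehyde-derived halves.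
- Forward: the two halves are joined to the diene and the cyclohexene ring arises in the cycloaddition. A 1,3-dioxepane (acetonide) ring then ties the two reduced carboxyl arms. The carbocycle is opened, both bridge carbons are exchanged for oxygen, and the oxolane closes last.
- Stereochemistry: all four centres come from the cycloaddition (E,E diene, Z dienophile, endo approach). Both carbon-to-oxygen migrations run with retention, and C5 is inverted twice (bromide formation, ring closure), so the tetrad arrives unchanged.
- Safeguards: the phenols travel as tosylates, which leaves both benzylic carbons too electron-poor to ionise during the substitutions and shields the arenes from ozone and peracid. One formate from the Baeyer–Villiger step is kept as mask, and later as trigger, for the C2 oxygen.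

Key step: step 7

Remark: Ar stands for 3,5-dimethoxy-4-(tosyloxy)phenyl, and from step 7 on the four stereocentres are called C2–C5 (oxolane numbering of the target). The three intermediates between the meso bis-formate and the meso oxolane are chiral. They are assumed to be carried as racemates (one enantiomer is drawn), which is harmless because both enantiomers close to the same meso ring.

Step 1
Reactants: 1 syringaldehyde (4-hydroxy-3,5-dimethoxybenzaldehyde)
Product: 2 4-formyl-2,6-dimethoxyphenyl 4-methylbenzenesulfonate (O-tosylsyringaldehyde)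
Conditions: TsCl, Et3N, DMAP (cat.), CH2Cl2, 0 °C → rt
Reagents that add atoms: 4-toluenesulfonyl chloride, Cc1ccc(S(=O)(=O)Cl)cc1
Why: Base-mediated O-sulfonylation of a phenol is routine, and the tosylate is chosen because it withstands hydride, ozone, peracid and mild base while turning the para oxygen from a donor into an acceptor.

Step 2
Reactants: 2 O-tosylsyringaldehyde
Product: 3 4-(hydroxymethyl)-2,6-dimethoxyphenyl 4-methylbenzenesulfonate
Conditions: NaBH4, MeOH/THF, 0 °C
Reagents that add atoms: none
Why: Borohydride reduction of an aromatic aldehyde is chemoselective, and aryl sulfonates are inert to it.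

Step 3
Reactants: 3 benzylic alcohol
Product: 4 4-(bromomethyl)-2,6-dimethoxyphenyl 4-methylbenzenesulfonate
Conditions: PBr3, CH2Cl2, 0 °C
Reagents that add atoms: phosphorus tribromide, BrP(Br)Br
Why: The primary benzylic alcohol is brominated by SN2 displacement of its phosphite ester, and no acid-labile group is present.

Step 4
Reactants: 4 benzylic bromide
Product: 5 diethyl {[3,5-dimethoxy-4-(tosyloxy)phenyl]methyl}phosphonate
Conditions: P(OEt)3 (neat), 130 °C
Reagents that add atoms: triethyl phosphite, CCOP(OCC)OCC
Why: The Michaelis–Arbuzov reaction of a primary benzylic bromide is driven by loss of the volatile alkyl bromide.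

Step 5
Reactants: 2 O-tosylsyringaldehyde; 6 (triphenylphosphoranylidene)acetaldehyde
Product: 7 (E)-3-[3,5-dimethoxy-4-(tosyloxy)phenyl]prop-2-enal (O-tosylsinapaldehyde)
Conditions: toluene, 90 °C
Reagents that add atoms: none
Why: Wittig olefination with a stabilised formyl ylide gives the E-enal, and one equivalent of ylide limits a second homologation.

Step 6
Reactants: 5 benzylphosphonate; 7 E-enal
Product: 8 (1E,3E)-1,4-bis[3,5-dimethoxy-4-(tosyloxy)phenyl]buta-1,3-diene
Conditions: NaH, THF, 0 °C → rt
Reagents that add atoms: none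
Why: In this Horner–Wadsworth–Emmons olefination the benzylic phosphonate carbanion adds 1,2 to the enal and forms the new double bond E, while the anhydrous non-nucleophilic base leaves the hindered aryl tosylates untouched.

Step 7
Reactants: 8 (E,E)-diene; 9 maleic anhydride
Product: 10 all-cis-3,6-bis[3,5-dimethoxy-4-(tosyloxy)phenyl]cyclohex-4-ene-1,2-dicarboxylic anhydride (meso; both aryl groups and the anhydride ring on one face)
Conditions: xylene, BHT (cat.), reflux (ca. 140 °C), excess 9; adduct crystallised on cooling
Reagents that add atoms: none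
Why: Heating brings the s-cis conformer of 8 and the electron-poor alkene of 9 together in a concerted, suprafacial–suprafacial [4+2] cycloaddition, the classical Diels–Alder reaction of (E,E)-1,4-diarylbuta-1,3-dienes with maleic anhydride. The cyclohexene ring closes intermolecularly through one cyclic six-electron transition state in which both new sigma bonds, the future C2–C3 and C4–C5, form together, while the central diene carbons become the CH=CH bridge between C2 and C5. C2 and C5 are set cis to each other by the E,E geometry of the diene (both aryl groups are outside substituents), and C3 and C4 are set cis to each other by the Z geometry locked in the ring of 9. The relation between the two pairs is set by the endo approach, in which the anhydride carbonyl groups lie under the diene carbons that become the bridge, so that aryl groups and anhydride ring end on the same face and the adduct is the meso all-cis isomer. Endo over exo is the only selectivity required, because both partners are symmetric and no regiochemical question arises; it is secured by the flat cyclic dienophile with its two carbonyl groups and by crystallising the kinetic adduct before cycloreversion can equilibrate it. Any residual E,Z diene cannot adopt the s-cis form and is left behind, and the slightly lowered donor strength of the tosyloxy-substituted diene is met by excess 9 at reflux.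

Step 8
Reactants: 10 all-cis anhydride
Product: 11 all-cis-[3,6-diAr-cyclohex-4-ene-1,2-diyl]dimethanol (meso)
Conditions: LiAlH4, THF, 0 °C → rt; then H2O
Reagents that add atoms: none
Why: Lithium aluminium hydride reduces the cyclic anhydride to the 1,4-diol without touching the isolated alkene or the aryl tosylates at or below room temperature, and hydride addition outruns enolisation, so all four stereocentres stay as set.

Step 9
Reactants: 11 all-cis diol
Product: 12 all-cis-8,11-diAr-4,4-dimethyl-3,5-dioxabicyclo[5.4.0]undec-9-ene (meso; cis-fused acetonide of 11)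
Conditions: Me2C(OMe)2, PPTS (cat.), CH2Cl2, rt
Reagents that add atoms: 2,2-dimethoxypropane, COC(C)(C)OC
Why: Acid-catalysed transketalisation closes the seven-membered 1,3-dioxepane on the cis-1,4-diol, masks both primary alcohols at once, and acts as a tether that keeps the C3 and C4 arms gauche and so later excludes the extended conformer that cannot cyclise.

Step 10
Reactants: 12 acetonide
Product: 14 meso-2,2'-(2,2-dimethyl-1,3-dioxepane-5,6-diyl)bis(2-Ar-acetaldehyde) (each CHO on C2 or C5 where the ring alkene carbon stood; used crude), via secondary ozonide 13 (not isolated)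
Conditions: O3, CH2Cl2, −78 °C; then PPh3, −78 °C → rt
Reagents that add atoms: ozone, [O-][O+]=O
Why: Ozonolysis attacks the only alkene from its open face, the sulfonylated arenes being too electron-poor to compete at low temperature, and the neutral phosphine work-up keeps the enolisable α-aryl aldehyde centres intact.

Step 11
Reactants: 14 meso dialdehyde
Product: 15 meso bis-formate, (2,2-dimethyl-1,3-dioxepane-5,6-diyl)bis(Ar-methylene) diformate (OCHO on C2 and C5 in place of CHO, configuration retained)
Conditions: mCPBA, NaHCO3, CH2Cl2, 0 °C → rt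
Reagents that add atoms: 3-chloroperoxybenzoic acid, OOC(=O)c1cccc(Cl)c1
Why: In the Baeyer–Villiger oxidation of α-branched α-aryl aldehydes the secondary benzylic carbon of the Criegee adduct migrates in preference to hydride and does so with retention, so each oxygen takes the place of a former bridge carbon on C2 and C5.

Step 12
Reactants: 15 meso bis-formate
Product: 16 hydroxy formate (racemic; C2–OCHO kept, C5–OH free, configuration unchanged)
Conditions: KHCO3 (cat.), MeOH/CH2Cl2, 0 °C, stopped near half conversion; recovered 15 resubmitted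
Reagents that add atoms: none
Why: Base-catalysed transesterification of formates can be stopped at 0 °C after the first cleavage to give a separable statistical mixture, and breaking the symmetry costs nothing because both enantiomers of 16 lead to the same meso product.

Step 13
Reactants: 16 hydroxy formate
Product: 17 bromo formate (racemic; C5–Br with inverted configuration, C2–OCHO unchanged)
Conditions: CBr4, PPh3 (added last, in portions), CH2Cl2, 0 °C
Reagents that add atoms: carbon tetrabromide, BrC(Br)(Br)Br
Why: In the Appel reaction bromide displaces the alkoxyphosphonium group by SN2 with inversion at C5, the electron-poor aryl group blocking ionisation, the formate keeping the C2 oxygen from closing the ring too early, and the order of addition avoiding the dibromomethylene ylide that could attack the formate.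

Step 14
Reactants: 17 bromo formate
Product: 19 meso all-cis-2,5-diAr-oxolane with its 3,4-bis(oxymethyl) arms bridged by isopropylidene, via bromo alcohol 18 (not isolated)
Conditions: K2CO3, MeOH/THF, 0 °C → rt
Reagents that add atoms: none
Why: Methanolysis of the formate frees the C2 oxygen, which displaces the benzylic bromide in a 5-exo-tet Williamson closure with a second inversion at C5, the same ester-cleavage/ring-closure sequence that turns halohydrin esters into epoxides without loss of configuration, so C5 regains its original sense and the ring is all-cis.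

Step 15
Reactants: 19 oxolane acetonide
Product: 20 [(2R,3R,4S,5S)-2,5-diAr-oxolane-3,4-diyl]dimethanol (meso, all-cis bis-tosylate)
Conditions: AcOH/THF/H2O, 40 °C
Reagents that add atoms: none
Why: The seven-membered isopropylidene ketal is hydrolysed by mild acid while the aryl groups are still sulfonylated, so the benzylic C2–O and C5–O bonds cannot ionise and epimerise.

Step 16
Reactants: 20 bis-tosylate diol
Product: 21 [(2R,3R,4S,5S)-2,5-bis(4-hydroxy-3,5-dimethoxyphenyl)oxolane-3,4-diyl]dimethanol (meso, all-cis; target)
Conditions: Mg, MeOH/THF, rt, under argon; then pH 7 phosphate buffer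
Reagents that add atoms: none
Why: Magnesium in methanol cleaves the S–O bond of aryl tosylates by single-electron transfer at room temperature regardless of the flanking methoxy groups, and the near-neutral quench avoids acid-induced as well as quinone-methide-mediated epimerisation of the freed 4-hydroxybenzyl ether centres.

**Compound list**

1 | syringaldehyde | COc1cc(C=O)cc(OC)c1O | starting material
2 | 4-formyl-2,6-dimethoxyphenyl 4-methylbenzenesulfonate | COc1cc(C=O)cc(OC)c1OS(=O)(=O)c2ccc(C)cc2 | intermediate
3 | 4-(hydroxymethyl)-2,6-dimethoxyphenyl 4-methylbenzenesulfonate | COc1cc(CO)cc(OC)c1OS(=O)(=O)c2ccc(C)cc2 | intermediate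
4 | 4-(bromomethyl)-2,6-dimethoxyphenyl 4-methylbenzenesulfonate | COc1cc(CBr)cc(OC)c1OS(=O)(=O)c2ccc(C)cc2 | intermediate
5 | diethyl {[3,5-dimethoxy-4-(tosyloxy)phenyl]methyl}phosphonate | CCOP(=O)(Cc1cc(OC)c(OS(=O)(=O)c2ccc(C)cc2)c(OC)c1)OCC | intermediate
6 | (triphenylphosphoranylidene)acetaldehyde | O=CC=P(c1ccccc1)(c2ccccc2)c3ccccc3 | starting material
7 | (E)-3-[3,5-dimethoxy-4-(tosyloxy)phenyl]prop-2-enal | COc1cc(/C=C/C=O)cc(OC)c1OS(=O)(=O)c2ccc(C)cc2 | intermediate
8 | (1E,3E)-1,4-bis[3,5-dimethoxy-4-(tosyloxy)phenyl]buta-1,3-diene | COc1cc(/C=C/C=C/c2cc(OC)c(OS(=O)(=O)c3ccc(C)cc3)c(OC)c2)cc(OC)c1OS(=O)(=O)c4ccc(C)cc4 | intermediate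
9 | maleic anhydride | O=C1OC(=O)C=C1 | starting material
10 | all-cis-3,6-diAr-cyclohex-4-ene-1,2-dicarboxylic anhydride (meso) | COc1cc([C@H]2C=C[C@@H](c3cc(OC)c(OS(=O)(=O)c4ccc(C)cc4)c(OC)c3)[C@@H](C(=O)O5)[C@H]2C5=O)cc(OC)c1OS(=O)(=O)c6ccc(C)cc6 | intermediate
11 | all-cis-[3,6-diAr-cyclohex-4-ene-1,2-diyl]dimethanol (meso) | COc1cc([C@H]2C=C[C@@H](c3cc(OC)c(OS(=O)(=O)c4ccc(C)cc4)c(OC)c3)[C@@H](CO)[C@H]2CO)cc(OC)c1OS(=O)(=O)c6ccc(C)cc6 | intermediate
12 | all-cis-8,11-diAr-4,4-dimethyl-3,5-dioxabicyclo[5.4.0]undec-9-ene (meso) | COc1cc([C@H]2C=C[C@@H](c3cc(OC)c(OS(=O)(=O)c4ccc(C)cc4)c(OC)c3)[C@@H](COC(C)(C)O5)[C@H]2C5)cc(OC)c1OS(=O)(=O)c6ccc(C)cc6 | intermediate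
13 | secondary ozonide of 12 (1,2,4-trioxolane across the former alkene carbons; configuration at these two acetal carbons left open) | COc1cc([C@H]2C7OOC(O7)[C@@H](c3cc(OC)c(OS(=O)(=O)c4ccc(C)cc4)c(OC)c3)[C@@H](COC(C)(C)O5)[C@H]2C5)cc(OC)c1OS(=O)(=O)c6ccc(C)cc6 | intermediate
14 | meso-2,2'-(2,2-dimethyl-1,3-dioxepane-5,6-diyl)bis(2-Ar-acetaldehyde) | O=C[C@H](c1cc(OC)c(OS(=O)(=O)c2ccc(C)cc2)c(OC)c1)[C@@H]3COC(C)(C)OC[C@@H]3[C@H](c4cc(OC)c(OS(=O)(=O)c5ccc(C)cc5)c(OC)c4)C=O | intermediate
15 | meso bis-formate | O=CO[C@H](c1cc(OC)c(OS(=O)(=O)c2ccc(C)cc2)c(OC)c1)[C@@H]3COC(C)(C)OC[C@@H]3[C@H](c4cc(OC)c(OS(=O)(=O)c5ccc(C)cc5)c(OC)c4)OC=O | intermediate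
16 | hydroxy formate (racemic, one enantiomer drawn) | O=CO[C@H](c1cc(OC)c(OS(=O)(=O)c2ccc(C)cc2)c(OC)c1)[C@@H]3COC(C)(C)OC[C@@H]3[C@H](c4cc(OC)c(OS(=O)(=O)c5ccc(C)cc5)c(OC)c4)O | intermediate
17 | bromo formate, C5 inverted (racemic) | O=CO[C@H](c1cc(OC)c(OS(=O)(=O)c2ccc(C)cc2)c(OC)c1)[C@@H]3COC(C)(C)OC[C@@H]3[C@@H](c4cc(OC)c(OS(=O)(=O)c5ccc(C)cc5)c(OC)c4)Br | intermediate
18 | bromo alcohol (racemic) | O[C@H](c1cc(OC)c(OS(=O)(=O)c2ccc(C)cc2)c(OC)c1)[C@@H]3COC(C)(C)OC[C@@H]3[C@@H](c4cc(OC)c(OS(=O)(=O)c5ccc(C)cc5)c(OC)c4)Br | intermediate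
19 | meso all-cis-2,5-diAr-oxolane 3,4-acetonide | COc1cc([C@H]2O[C@@H](c3cc(OC)c(OS(=O)(=O)c4ccc(C)cc4)c(OC)c3)[C@@H](COC(C)(C)O5)[C@H]2C5)cc(OC)c1OS(=O)(=O)c6ccc(C)cc6 | intermediate
20 | meso all-cis-[2,5-diAr-oxolane-3,4-diyl]dimethanol | COc1cc([C@H]2O[C@@H](c3cc(OC)c(OS(=O)(=O)c4ccc(C)cc4)c(OC)c3)[C@@H](CO)[C@H]2CO)cc(OC)c1OS(=O)(=O)c6ccc(C)cc6 | intermediate
21 | [(2R,3R,4S,5S)-2,5-bis(4-hydroxy-3,5-dimethoxyphenyl)oxolane-3,4-diyl]dimethanol | COc1cc([C@H]2O[C@@H](c3cc(OC)c(O)c(OC)c3)[C@@H](CO)[C@H]2CO)cc(OC)c1O | target

**Step count**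

Total: 16 steps. Longest linear sequence: 15 steps (steps 1–4 and 6–16 from syringaldehyde); step 5 is the side branch.

**Steps most likely to fail**

**Step 14 (ring closure).**
- Risk: base-induced E2 elimination across C4–C5, or capture of the benzylic bromide by methoxide, may outrun the crowded all-cis transition state.
- Fallback: no substitution takes place at C5. C4 and C5 are reset by hydrogenation under the control of C2 and C3. The fallback sets out from 16. Dess–Martin periodinane in CH2Cl2 should give the keto formate F7. KHCO3 in MeOH removes the formate, and the hydroxy ketone closes to the cyclic hemiketal F8. MsCl/Et3N dehydrates this to the 2,3-dihydrofuran F9 (C4=C5 enol ether). Hydrogenation over Rh/Al2O3 in EtOAc should add both hydrogens to the face opposite the C2 aryl group and the C3 arm, as in the known reduction of tetrasubstituted furans to all-cis oxolanes. The route is rejoined at 19.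

**Step 13 (invertive bromination).**
- Risk: configuration at C5 may erode through degenerate bromide exchange at the benzylic carbon while the slow displacement at the β-branched centre proceeds.
- Fallback: the leaving group is introduced with inversion as a sulfonate, whose counter-ion cannot re-attack. The fallback sets out from 16. A Mitsunobu reaction with Zn(OTs)2, DIAD and PPh3 in toluene should give the C5-inverted formate tosylate F5. K2CO3 in MeOH/THF then frees the hydroxy tosylate F6, which closes by the same 5-exo-tet displacement. The route is rejoined at 19.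

**Step 11 (Baeyer–Villiger oxidation).**
- Risk: hydride migration in the Criegee adduct (oxidation to the acid level instead of oxygen insertion), and enolisation of the α-aryl aldehyde during a slow oxidation, with loss of configuration at C2 and C5.
- Fallback: the exchange is run from the more robust carboxylic acid by the carboxy-inversion reaction. The fallback sets out from 14. Pinnick oxidation (NaClO2, NaH2PO4, 2-methylbut-2-ene, t-BuOH/H2O) should give the meso diacid F1. DCC coupling with mCPBA gives the bis(diacyl peroxide) F2. Warming in acetonitrile rearranges this, with migration of each benzylic carbon under retention, to the bis(acyl carbonate) F3. K2CO3 in MeOH gives the meso diol F4. One equivalent of formic acetic anhydride in pyridine monoformylates it, and the route is rejoined at 16.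

**Further compounds**

F1 | step 11 | meso diacid (CO2H on C2 and C5) | OC(=O)[C@H](c1cc(OC)c(OS(=O)(=O)c2ccc(C)cc2)c(OC)c1)[C@@H]3COC(C)(C)OC[C@@H]3[C@H](c4cc(OC)c(OS(=O)(=O)c5ccc(C)cc5)c(OC)c4)C(=O)O
F2 | step 11 | meso bis(3-chlorobenzoyl acyl peroxide) | O=C(OOC(=O)c6cccc(Cl)c6)[C@H](c1cc(OC)c(OS(=O)(=O)c2ccc(C)cc2)c(OC)c1)[C@@H]3COC(C)(C)OC[C@@H]3[C@H](c4cc(OC)c(OS(=O)(=O)c5ccc(C)cc5)c(OC)c4)C(=O)OOC(=O)c7cccc(Cl)c7
F3 | step 11 | meso bis(3-chlorobenzoyl carbonate) | O=C(OC(=O)c6cccc(Cl)c6)O[C@H](c1cc(OC)c(OS(=O)(=O)c2ccc(C)cc2)c(OC)c1)[C@@H]3COC(C)(C)OC[C@@H]3[C@H](c4cc(OC)c(OS(=O)(=O)c5ccc(C)cc5)c(OC)c4)OC(=O)OC(=O)c7cccc(Cl)c7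
F4 | step 11 | meso diol (OH on C2 and C5) | O[C@H](c1cc(OC)c(OS(=O)(=O)c2ccc(C)cc2)c(OC)c1)[C@@H]3COC(C)(C)OC[C@@H]3[C@H](c4cc(OC)c(OS(=O)(=O)c5ccc(C)cc5)c(OC)c4)O
F5 | step 13 | formate tosylate, C5 inverted (racemic) | O=CO[C@H](c1cc(OC)c(OS(=O)(=O)c2ccc(C)cc2)c(OC)c1)[C@@H]3COC(C)(C)OC[C@@H]3[C@@H](c4cc(OC)c(OS(=O)(=O)c5ccc(C)cc5)c(OC)c4)OS(=O)(=O)c6ccc(C)cc6
F6 | step 13 | hydroxy tosylate, C5 inverted (racemic) | O[C@H](c1cc(OC)c(OS(=O)(=O)c2ccc(C)cc2)c(OC)c1)[C@@H]3COC(C)(C)OC[C@@H]3[C@@H](c4cc(OC)c(OS(=O)(=O)c5ccc(C)cc5)c(OC)c4)OS(=O)(=O)c6ccc(C)cc6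
F7 | step 14 | keto formate (racemic) | O=CO[C@H](c1cc(OC)c(OS(=O)(=O)c2ccc(C)cc2)c(OC)c1)[C@@H]3COC(C)(C)OC[C@@H]3C(=O)c4cc(OC)c(OS(=O)(=O)c5ccc(C)cc5)c(OC)c4
F8 | step 14 | cyclic hemiketal (racemic, anomeric centre open) | COc1cc([C@H]2OC(O)(c3cc(OC)c(OS(=O)(=O)c4ccc(C)cc4)c(OC)c3)[C@@H](COC(C)(C)O5)[C@H]2C5)cc(OC)c1OS(=O)(=O)c6ccc(C)cc6
F9 | step 14 | 2,3-dihydrofuran with C4=C5 (racemic) | COc1cc([C@H]2OC(c3cc(OC)c(OS(=O)(=O)c4ccc(C)cc4)c(OC)c3)=C(COC(C)(C)O5)[C@H]2C5)cc(OC)c1OS(=O)(=O)c6ccc(C)cc6
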